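Time is what you watch on this bench: both flasks you take over, oak and cedar, are read at 2.0 d.

| flask | starting material | reagent | initiator | remark | time |
|---|---|---|---|---|---|
| eta | 0.50 M | 0.90 M | 5.7 mM | run made earlier |  |
| delta | 0.50 M | 0.90 M | 7.5 mM | run made earlier |  |
| epsilon | 0.50 M | 0.90 M | 8.2 mM | run made earlier |  |
| beta | 0.34 M | 0.90 M | 5 mM | run made earlier |  |
| oak | 0.25 M | 0.900 M | 10 mM |  | 2.0 d |
| cedar | 0.50 M | 0.900 M | 5.0 mM |  | 2.0 d |

| run | time / h | target / % | isomer of the product / % |
|---|---|---|---|
| eta | 12.0 | 84.0 | 7.1 |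
| eta | 25.0 | 83.7 | 16.5 |
| eta | 40.0 | 75.5 | 25.2 |
| eta | 50.0 | 69.8 | 29.6 |
| delta | 6.00 | 73.5 | 3.0 |
| delta | 15.0 | 87.5 | 10.8 |
| delta | 30.0 | 79.8 | 20.0 |
| delta | 50.0 | 69.1 | 29.8 |
| epsilon | 6.00 | 74.7 | 2.5 |
| epsilon | 15.0 | 88.1 | 9.4 |
| epsilon | 30.0 | 79.5 | 18.9 |
| epsilon | 50.0 | 70.4 | 30.9 |
| beta | 6.00 | 66.8 | 2.6 |
| beta | 15.0 | 85.1 | 8.1 |
| beta | 30.0 | 80.7 | 18.2 |
| beta | 50.0 | 70.1 | 29.5 |

(standard deviation of a reading: 0.5 percentage points)

- the winner by share of target in all that became target or isomer of the product; "neither" if no more than 2 percentage points parts them (oak / cedar / neither)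
- share of target in all that became target or isomer of the product, oak
- share of target in all that became target or isomer of the product, cedar

- the analysis behind the earlier runs scatters by 0.5 percentage points, standard deviation
- the share counts what is present at the end, not what went on to other products

By 15.0 h the delta run holds 98.3% of its charge as target plus isomer, and at 50.0 h it holds 98.9%, so the sum stands while the split moves. The share of target in the delta run reads 89.0% and then 69.9% at those readings, which gives 0.00692 h⁻¹: this is the drift constant, the fall in the logarithm of the share per hour once that sum stands, a reading from the delta run that carries its scatter.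

My own reckoning carries it to 2.0 d and expects a target share of 70.8% in either flask. Leave the charges alone and mind the clock: with initiator from 5 mM to 8.2 mM, the earlier runs read isomer between 29.5% and 30.9% at 50.0 h. Oak's initiator, 10 mM, lies beyond them.

The forecast says neither, with 70.8% for oak (66.5% to 73%) and 71.2% for cedar (69.5% to 72.8%), since “the later curve is the same in all four runs”.

    initiator → 2 initiating radical (k = 0.00220 h⁻¹)
    starting material + initiating radical → capped initiator + first chain carrier (k = 1.40 × 10⁵ M⁻¹ s⁻¹)
    reagent + first chain carrier → target + second chain carrier (k = 20000 M⁻¹ s⁻¹)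
    starting material + second chain carrier → by-product + first chain carrier (k = 3.50 × 10⁷ M⁻¹ h⁻¹)
    2 first chain carrier → ended chains A (k = 2.40 × 10⁷ M⁻¹ s⁻¹)
    2 second chain carrier → ended chains B (k = 1.00 × 10⁸ M⁻¹ s⁻¹)
    target ⇌ isomer of the product (K = 1.20, k = 0.00950 h⁻¹)
    target → over-reaction product (k = 8.50 × 10⁻⁵ h⁻¹)

The flasks give 70.7% for oak and 71.4% for cedar, where the drift constant gave 70.8%; they lie 0.70 percentage points apart, so neither wins. Oak's relaxation half-life of target and isomer by that step alone, both ways together, is 1.66 d against a run of 2.0 d, and its share stands lower, at 45.3%, after 20.0 d: the split read at 2.0 d is one under kinetic, not thermodynamic, control. Reading oak at 1.57 d or 2.53 d moves its share by 5 points, and the margin is 2 points. For oak read at 3.0 d the drift constant gives 60.0%; that neighbouring flask gives 62.0%.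

The data stem from a simulated flask from invented constants; noise was put on by code.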